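**Retrosynthetic overview**
- Target ⇐ phenol deacetylation, C7‑hydroxyl‑directed epoxidation of the C1=C2 cyclopentene, and selective acylation of the C5 hydroxyl.
- Five‑membered ring (formed second) ⇐ ring‑closing metathesis of a C8a vinyl and a C3a methallyl group; the methallyl group comes from 1,2‑addition and anionic oxy‑Cope rearrangement on a cycloheptenecarbaldehyde.
- Seven‑membered ring (formed first) ⇐ ring‑closing metathesis of an acyclic vinyl / 2‑substituted acrolein.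
- Acyclic chain ⇐ key intermolecular Evans syn aldol (C4–C5 bond) between an N‑isovaleryl oxazolidinone and an aldehyde made from (R)‑linalool, which supplies the C7 carbinol centre.

Assumption: (R)‑(−)‑linalool and (R)‑4‑benzyl‑2‑oxazolidinone are bought in high enantiomeric purity; locants C1–C8a are azulene numbering of the target (C1/C2 epoxide, C4 isopropyl carbon, C5 acyloxy carbon, C7 carbinol, C3a/C8a ring fusion).
Abbreviation: TBS = tert‑butyldimethylsilyl.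

**Route**

Step 1
Reactants: 1 (R)‑(−)‑linalool
Product: 2 tert‑butyl{[(3R)‑3,7‑dimethylocta‑1,6‑dien‑3‑yl]oxy}dimethylsilane
Conditions: TBSOTf, 2,6‑lutidine, CH2Cl2, 0 °C → rt
Reagents that add atoms: tert‑butyldimethylsilyl triflate, CC(C)(C)[Si](C)(C)OS(=O)(=O)C(F)(F)F
Why: Silyl triflate silylation protects the hindered tertiary alcohol without touching the C7 stereocentre, which comes from the chiral pool.

Step 2
Reactants: 2 linalool TBS ether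
Product: 4 (3R)‑3‑(TBSO)‑3,7‑dimethyloct‑6‑en‑1‑ol, via B‑alkyl‑9‑BBN adduct 3 (not isolated)
Conditions: 9‑BBN, THF, 0 °C → rt; then NaOH (aq), H2O2, 0 °C
Reagents that add atoms: 9‑borabicyclo[3.3.1]nonane, C1CCC2CCCC1B2 (kept in 3 only); hydrogen peroxide, OO
Why: Brown hydroboration–oxidation with bulky 9‑BBN takes only the monosubstituted vinyl group, anti‑Markovnikov, and leaves the trisubstituted alkene.

Step 3
Reactants: 4 primary alcohol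
Product: 5 (3R)‑3‑(TBSO)‑3,7‑dimethyloct‑6‑enal
Conditions: Dess–Martin periodinane, CH2Cl2, rt
Reagents that add atoms: none
Why: Dess–Martin oxidation gives the aldehyde under neutral conditions that do not eliminate the β‑silyloxy group.

Step 4
Reactants: 6 (4R)‑4‑benzyl‑1,3‑oxazolidin‑2‑one; 7 3‑methylbutanoyl chloride
Product: 8 (4R)‑4‑benzyl‑3‑(3‑methylbutanoyl)‑1,3‑oxazolidin‑2‑one
Conditions: Et3N, DMAP (cat.), CH2Cl2, 0 °C → rt
Reagents that add atoms: none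
Why: DMAP‑catalysed N‑acylation of the oxazolidinone with the acid chloride is a standard imide formation.

Step 5 (key step)
Reactants: 8 N‑isovaleryl oxazolidinone; 5 aldehyde
Product: 11 (4R)‑4‑benzyl‑3‑[(2R,3S,5R)‑5‑(TBSO)‑3‑hydroxy‑5,9‑dimethyl‑2‑(propan‑2‑yl)dec‑8‑enoyl]‑1,3‑oxazolidin‑2‑one, via dibutylboron Z‑enolate 9 (not isolated), via dibutylboron aldolate 10 (not isolated)
Conditions: Bu2BOTf, Et3N, CH2Cl2, 0 °C; then 5, −78 → 0 °C; then pH 7 buffer, MeOH, H2O2, 0 °C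
Reagents that add atoms: dibutylboron triflate, CCCCB(CCCC)OS(=O)(=O)C(F)(F)F (kept in 9 and 10 only)
Why: In this intermolecular Evans syn aldol the Z‑boron enolate reacts through a Zimmerman–Traxler chair on the face left open by the (R)‑benzyl auxiliary, setting C4 (isopropyl) and C5 (carbinol) as the 2R,3S syn pair, which is the trans arrangement in the later ring.

Step 6
Reactants: 11 aldol adduct
Product: 12 (2R,3S,5R)‑5‑(TBSO)‑3‑hydroxy‑N‑methoxy‑N,5,9‑trimethyl‑2‑(propan‑2‑yl)dec‑8‑enamide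
Conditions: MeNH(OMe)·HCl, AlMe3, CH2Cl2, −20 → 0 °C
Reagents that add atoms: N,O‑dimethylhydroxylamine hydrochloride, CNOC.Cl
Why: Aluminium‑amide transamination, assisted by the free β‑hydroxyl, cleaves the auxiliary to the Weinreb amide without epimerising C4.

Step 7
Reactants: 12 β‑hydroxy Weinreb amide
Product: 13 (2R,3S,5R)‑3,5‑bis(TBSO)‑N‑methoxy‑N,5,9‑trimethyl‑2‑(propan‑2‑yl)dec‑8‑enamide
Conditions: TBSOTf, 2,6‑lutidine, CH2Cl2, 0 °C
Reagents that add atoms: tert‑butyldimethylsilyl triflate, CC(C)(C)[Si](C)(C)OS(=O)(=O)C(F)(F)F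
Why: Silyl triflate silylation protects the hindered C5 hydroxyl so that it survives the organometallic and basic steps ahead.

Step 8
Reactants: 13 Weinreb amide
Product: 14 (2R,3S,5R)‑3,5‑bis(TBSO)‑5,9‑dimethyl‑2‑(propan‑2‑yl)dec‑8‑enal
Conditions: i‑Bu2AlH, THF, −78 °C
Reagents that add atoms: none
Why: Weinreb amide reduction stops at the aldehyde because the chelated tetrahedral aluminium intermediate collapses only on work‑up.

Step 9
Reactants: 14 aldehyde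
Product: 15 (3S,4S,6R)‑4,6‑bis(TBSO)‑6,10‑dimethyl‑3‑(propan‑2‑yl)undeca‑1,9‑diene
Conditions: Ph3PCH3Br, KN(SiMe3)2, THF, 0 °C; then 14, −78 → 0 °C
Reagents that add atoms: methyltriphenylphosphonium bromide, C[P+](c1ccccc1)(c1ccccc1)c1ccccc1.[Br-]
Why: Wittig methylenation at low temperature turns the formyl carbon (future C3a) into a vinyl group without epimerising the adjacent C4 centre.

Step 10
Reactants: 15 diene
Product: 16 3‑{(3R,5S,6S)‑3,5‑bis(TBSO)‑3‑methyl‑6‑(propan‑2‑yl)oct‑7‑en‑1‑yl}‑2,2‑dimethyloxirane (both oxirane epimers)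
Conditions: mCPBA (1.05 equiv), CH2Cl2, 0 °C
Reagents that add atoms: 3‑chloroperoxybenzoic acid, OOC(=O)c1cccc(Cl)c1
Why: Prilezhaev epoxidation is much faster at the electron‑rich trisubstituted alkene than at the hindered monosubstituted vinyl group.

Step 11
Reactants: 16 epoxide
Product: 17 (4R,6S,7S)‑4,6‑bis(TBSO)‑4‑methyl‑7‑(propan‑2‑yl)non‑8‑enal
Conditions: H5IO6, THF–H2O, 0 °C
Reagents that add atoms: none
Why: Periodic acid opens the trisubstituted epoxide and cleaves the resulting glycol (Malaprade cleavage) to the aldehyde and acetone, leaving the vinyl group intact.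

Step 12
Reactants: 17 aldehyde
Product: 18 (4R,6S,7S)‑4,6‑bis(TBSO)‑4‑methyl‑2‑methylidene‑7‑(propan‑2‑yl)non‑8‑enal
Conditions: 37% aq. CH2O, pyrrolidine (10 mol%), propanoic acid (10 mol%), i‑PrOH, 45 °C
Reagents that add atoms: formaldehyde, C=O
Why: Amine‑catalysed Mannich condensation and elimination (α‑methylenation) converts the unbranched aldehyde into the 2‑substituted acrolein needed for ring closure.

Step 13
Reactants: 18 vinyl / 2‑substituted acrolein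
Product: 19 (3S,4S,6R)‑4,6‑bis(TBSO)‑6‑methyl‑3‑(propan‑2‑yl)cyclohept‑1‑ene‑1‑carbaldehyde
Conditions: second‑generation Grubbs catalyst RuCl2(=CHPh)(H2IMes)(PCy3) (10 mol%), toluene (5 mM), 80 °C
Reagents that add atoms: none
Why: Ring‑closing metathesis starts at the terminal vinyl group and closes onto the acrolein alkene, helped by the fully substituted C7, forming the seven‑membered ring with loss of ethene.

Step 14
Reactants: 19 cycloheptenecarbaldehyde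
Product: 20 1‑{(3S,4S,6R)‑4,6‑bis(TBSO)‑6‑methyl‑3‑(propan‑2‑yl)cyclohept‑1‑en‑1‑yl}‑3‑methylbut‑3‑en‑1‑ol (both carbinol epimers)
Conditions: 2‑methylallylmagnesium chloride, THF, −78 °C
Reagents that add atoms: 2‑methylallylmagnesium chloride, CC(=C)C[Mg]Cl
Why: Allylic Grignard reagents add 1,2 to enals, giving the 1,5‑dien‑3‑ol needed for the sigmatropic shift; the carbinol centre is lost later, so its configuration does not matter.

Step 15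
Reactants: 20 dienol
Product: 23 (2S,3S,4S,6R)‑4,6‑bis(TBSO)‑6‑methyl‑2‑(2‑methylprop‑2‑en‑1‑yl)‑3‑(propan‑2‑yl)cycloheptane‑1‑carbaldehyde (both epimers at the formyl‑bearing carbon), via potassium alkoxide 21 (not isolated), via potassium enolate 22 (not isolated)
Conditions: KH, 18‑crown‑6, THF, 0 °C → rt; then aq. NH4Cl, −78 °C
Reagents that add atoms: potassium hydride, [H-].[K+] (potassium kept in 21 and 22 only)
Why: The anionic oxy‑Cope rearrangement passes the methallyl terminus to C3a through a chair transition state on the ring face opposite the adjacent C4 isopropyl group, so both carbinol epimers give the same C3a configuration.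

Step 16
Reactants: 23 aldehyde epimer mixture
Product: 24 (1S,2S,3S,4S,6R)‑4,6‑bis(TBSO)‑6‑methyl‑2‑(2‑methylprop‑2‑en‑1‑yl)‑3‑(propan‑2‑yl)cycloheptane‑1‑carbaldehyde
Conditions: K2CO3 (0.2 equiv), MeOH, rt
Reagents that add atoms: none
Why: Base‑mediated enolisation and reprotonation funnels the mixture to the thermodynamic isomer with formyl trans to methallyl (all four contiguous substituents equatorial), which sets C8a.

Step 17
Reactants: 24 trans aldehyde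
Product: 25 (1R,2R,3S,4S,6R)‑1‑ethenyl‑4,6‑bis(TBSO)‑6‑methyl‑2‑(2‑methylprop‑2‑en‑1‑yl)‑3‑(propan‑2‑yl)cycloheptane
Conditions: Ph3PCH3Br, KN(SiMe3)2, THF, 0 °C; then 24, −78 → 0 °C
Reagents that add atoms: methyltriphenylphosphonium bromide, C[P+](c1ccccc1)(c1ccccc1)c1ccccc1.[Br-]
Why: Wittig methylenation gives the C8a vinyl group, and the aldehyde is already the thermodynamic epimer, so basic conditions cannot erode it.

Step 18
Reactants: 25 vinyl / methallyl diene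
Product: 26 (3aR,4S,5S,7R,8aS)‑5,7‑bis(TBSO)‑2,7‑dimethyl‑4‑(propan‑2‑yl)‑3,3a,4,5,6,7,8,8a‑octahydroazulene
Conditions: second‑generation Grubbs catalyst RuCl2(=CHPh)(H2IMes)(PCy3) (5 mol%), CH2Cl2, 40 °C
Reagents that add atoms: none
Why: Ring‑closing metathesis of the vicinal trans vinyl and methallyl groups forms the trisubstituted methylcyclopentene with the double bond fixed at C1=C2 and the trans ring fusion retained.

Step 19
Reactants: 26 bis‑silyl ether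
Product: 27 (3aR,4S,5S,7R,8aS)‑2,7‑dimethyl‑4‑(propan‑2‑yl)‑3,3a,4,5,6,7,8,8a‑octahydroazulene‑5,7‑diol
Conditions: Bu4NF, THF, 60 °C
Reagents that add atoms: none
Why: Fluoride desilylation removes both TBS groups from a substrate with no base‑sensitive functionality.

Step 20
Reactants: 27 diol; 28 4‑(acetyloxy)benzoyl chloride
Product: 29 (3aR,4S,5S,7R,8aS)‑7‑hydroxy‑2,7‑dimethyl‑4‑(propan‑2‑yl)‑3,3a,4,5,6,7,8,8a‑octahydroazulen‑5‑yl 4‑(acetyloxy)benzoate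
Conditions: pyridine, DMAP (cat.), CH2Cl2, 0 °C → rt
Reagents that add atoms: none
Why: DMAP‑catalysed acylation takes the secondary C5 hydroxyl and leaves the tertiary C7 hydroxyl, which is far less reactive.

Step 21
Reactants: 29 hydroxy alkene ester
Product: 30 (1S,2R,3aR,4S,5S,7R,8aS)‑1,2‑epoxy‑7‑hydroxy‑2,7‑dimethyl‑4‑(propan‑2‑yl)decahydroazulen‑5‑yl 4‑(acetyloxy)benzoate
Conditions: VO(acac)2 (10 mol%), t‑BuOOH (decane solution), toluene, rt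
Reagents that add atoms: tert‑butyl hydroperoxide, CC(C)(C)OO
Why: In this vanadium‑catalysed hydroxyl‑directed epoxidation the vanadate ester of the bishomoallylic C7 hydroxyl delivers oxygen to the alkene face syn to that hydroxyl, setting C1 and C2; the syn epoxy alcohol cannot cyclise to an ether.

Step 22
Reactants: 30 aryl acetate
Product: 31 (1S,2R,3aR,4S,5S,7R,8aS)‑1,2‑epoxy‑7‑hydroxy‑2,7‑dimethyl‑4‑(propan‑2‑yl)decahydroazulen‑5‑yl 4‑hydroxybenzoate (target, CNP0245441.1)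
Conditions: K2CO3 (1 equiv), MeOH, 0 °C; then aq. NH4Cl
Reagents that add atoms: none
Why: Base‑mediated transesterification cleaves the phenolic acetate much faster than the hindered alkyl benzoate, which the resulting phenoxide further deactivates, and the epoxide is inert to these conditions.

**Compound list**
1 | (R)‑(−)‑linalool | C=C[C@](C)(O)CCC=C(C)C | starting material
2 | tert‑butyl{[(3R)‑3,7‑dimethylocta‑1,6‑dien‑3‑yl]oxy}dimethylsilane | C=C[C@](C)(O[Si](C)(C)C(C)(C)C)CCC=C(C)C | intermediate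
3 | 9‑[(3S)‑3‑(TBSO)‑3,7‑dimethyloct‑6‑en‑1‑yl]‑9‑borabicyclo[3.3.1]nonane | C1CCC2CCCC1B2CC[C@](C)(O[Si](C)(C)C(C)(C)C)CCC=C(C)C | intermediate
4 | (3R)‑3‑(TBSO)‑3,7‑dimethyloct‑6‑en‑1‑ol | OCC[C@](C)(O[Si](C)(C)C(C)(C)C)CCC=C(C)C | intermediate
5 | (3R)‑3‑(TBSO)‑3,7‑dimethyloct‑6‑enal | O=CC[C@](C)(O[Si](C)(C)C(C)(C)C)CCC=C(C)C | intermediate
6 | (4R)‑4‑benzyl‑1,3‑oxazolidin‑2‑one | O=C1N[C@H](Cc2ccccc2)CO1 | starting material
7 | 3‑methylbutanoyl chloride | CC(C)CC(Cl)=O | starting material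
8 | (4R)‑4‑benzyl‑3‑(3‑methylbutanoyl)‑1,3‑oxazolidin‑2‑one | CC(C)CC(=O)N1[C@H](Cc2ccccc2)COC1=O | intermediate
9 | (4R)‑4‑benzyl‑3‑{(1Z)‑1‑[(dibutylboranyl)oxy]‑3‑methylbut‑1‑en‑1‑yl}‑1,3‑oxazolidin‑2‑one | CC(C)/C=C(\OB(CCCC)CCCC)N1[C@H](Cc2ccccc2)COC1=O | intermediate
10 | (4R)‑4‑benzyl‑3‑[(2R,3S,5R)‑5‑(TBSO)‑3‑[(dibutylboranyl)oxy]‑5,9‑dimethyl‑2‑(propan‑2‑yl)dec‑8‑enoyl]‑1,3‑oxazolidin‑2‑one | CC(C)[C@@H](C(=O)N1[C@H](Cc2ccccc2)COC1=O)[C@@H](OB(CCCC)CCCC)C[C@](C)(O[Si](C)(C)C(C)(C)C)CCC=C(C)C | intermediate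
11 | (4R)‑4‑benzyl‑3‑[(2R,3S,5R)‑5‑(TBSO)‑3‑hydroxy‑5,9‑dimethyl‑2‑(propan‑2‑yl)dec‑8‑enoyl]‑1,3‑oxazolidin‑2‑one | CC(C)[C@@H](C(=O)N1[C@H](Cc2ccccc2)COC1=O)[C@@H](O)C[C@](C)(O[Si](C)(C)C(C)(C)C)CCC=C(C)C | intermediate
12 | (2R,3S,5R)‑5‑(TBSO)‑3‑hydroxy‑N‑methoxy‑N,5,9‑trimethyl‑2‑(propan‑2‑yl)dec‑8‑enamide | CC(C)[C@@H](C(=O)N(C)OC)[C@@H](O)C[C@](C)(O[Si](C)(C)C(C)(C)C)CCC=C(C)C | intermediate
13 | (2R,3S,5R)‑3,5‑bis(TBSO)‑N‑methoxy‑N,5,9‑trimethyl‑2‑(propan‑2‑yl)dec‑8‑enamide | CC(C)[C@@H](C(=O)N(C)OC)[C@@H](O[Si](C)(C)C(C)(C)C)C[C@](C)(O[Si](C)(C)C(C)(C)C)CCC=C(C)C | intermediate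
14 | (2R,3S,5R)‑3,5‑bis(TBSO)‑5,9‑dimethyl‑2‑(propan‑2‑yl)dec‑8‑enal | CC(C)[C@@H](C=O)[C@@H](O[Si](C)(C)C(C)(C)C)C[C@](C)(O[Si](C)(C)C(C)(C)C)CCC=C(C)C | intermediate
15 | (3S,4S,6R)‑4,6‑bis(TBSO)‑6,10‑dimethyl‑3‑(propan‑2‑yl)undeca‑1,9‑diene | CC(C)[C@@H](C=C)[C@@H](O[Si](C)(C)C(C)(C)C)C[C@](C)(O[Si](C)(C)C(C)(C)C)CCC=C(C)C | intermediate
16 | 3‑{(3R,5S,6S)‑3,5‑bis(TBSO)‑3‑methyl‑6‑(propan‑2‑yl)oct‑7‑en‑1‑yl}‑2,2‑dimethyloxirane (both oxirane epimers) | CC(C)[C@@H](C=C)[C@@H](O[Si](C)(C)C(C)(C)C)C[C@](C)(O[Si](C)(C)C(C)(C)C)CCC1OC1(C)C | intermediate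
17 | (4R,6S,7S)‑4,6‑bis(TBSO)‑4‑methyl‑7‑(propan‑2‑yl)non‑8‑enal | CC(C)[C@@H](C=C)[C@@H](O[Si](C)(C)C(C)(C)C)C[C@](C)(O[Si](C)(C)C(C)(C)C)CCC=O | intermediate
18 | (4R,6S,7S)‑4,6‑bis(TBSO)‑4‑methyl‑2‑methylidene‑7‑(propan‑2‑yl)non‑8‑enal | CC(C)[C@@H](C=C)[C@@H](O[Si](C)(C)C(C)(C)C)C[C@](C)(O[Si](C)(C)C(C)(C)C)CC(=C)C=O | intermediate
19 | (3S,4S,6R)‑4,6‑bis(TBSO)‑6‑methyl‑3‑(propan‑2‑yl)cyclohept‑1‑ene‑1‑carbaldehyde | CC(C)[C@H]1C=C(C=O)C[C@@](C)(O[Si](C)(C)C(C)(C)C)C[C@@H]1O[Si](C)(C)C(C)(C)C | intermediate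
20 | 1‑{(3S,4S,6R)‑4,6‑bis(TBSO)‑6‑methyl‑3‑(propan‑2‑yl)cyclohept‑1‑en‑1‑yl}‑3‑methylbut‑3‑en‑1‑ol (both carbinol epimers) | CC(C)[C@H]1C=C(C(O)CC(C)=C)C[C@@](C)(O[Si](C)(C)C(C)(C)C)C[C@@H]1O[Si](C)(C)C(C)(C)C | intermediate
21 | potassium 1‑{(3S,4S,6R)‑4,6‑bis(TBSO)‑6‑methyl‑3‑(propan‑2‑yl)cyclohept‑1‑en‑1‑yl}‑3‑methylbut‑3‑en‑1‑olate (both epimers) | CC(C)[C@H]1C=C(C([O-])CC(C)=C)C[C@@](C)(O[Si](C)(C)C(C)(C)C)C[C@@H]1O[Si](C)(C)C(C)(C)C.[K+] | intermediate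
22 | potassium {(2S,3S,4S,6R)‑4,6‑bis(TBSO)‑6‑methyl‑2‑(2‑methylprop‑2‑en‑1‑yl)‑3‑(propan‑2‑yl)cycloheptylidene}methanolate | CC(C)[C@H]1[C@H](CC(C)=C)C(=C[O-])C[C@@](C)(O[Si](C)(C)C(C)(C)C)C[C@@H]1O[Si](C)(C)C(C)(C)C.[K+] | intermediate
23 | (2S,3S,4S,6R)‑4,6‑bis(TBSO)‑6‑methyl‑2‑(2‑methylprop‑2‑en‑1‑yl)‑3‑(propan‑2‑yl)cycloheptane‑1‑carbaldehyde (both epimers at the formyl‑bearing carbon) | CC(C)[C@H]1[C@H](CC(C)=C)C(C=O)C[C@@](C)(O[Si](C)(C)C(C)(C)C)C[C@@H]1O[Si](C)(C)C(C)(C)C | intermediate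
24 | (1S,2S,3S,4S,6R)‑4,6‑bis(TBSO)‑6‑methyl‑2‑(2‑methylprop‑2‑en‑1‑yl)‑3‑(propan‑2‑yl)cycloheptane‑1‑carbaldehyde | CC(C)[C@H]1[C@H](CC(C)=C)[C@@H](C=O)C[C@@](C)(O[Si](C)(C)C(C)(C)C)C[C@@H]1O[Si](C)(C)C(C)(C)C | intermediate
25 | (1R,2R,3S,4S,6R)‑1‑ethenyl‑4,6‑bis(TBSO)‑6‑methyl‑2‑(2‑methylprop‑2‑en‑1‑yl)‑3‑(propan‑2‑yl)cycloheptane | CC(C)[C@H]1[C@H](CC(C)=C)[C@@H](C=C)C[C@@](C)(O[Si](C)(C)C(C)(C)C)C[C@@H]1O[Si](C)(C)C(C)(C)C | intermediate
26 | (3aR,4S,5S,7R,8aS)‑5,7‑bis(TBSO)‑2,7‑dimethyl‑4‑(propan‑2‑yl)‑3,3a,4,5,6,7,8,8a‑octahydroazulene | CC(C)[C@H]1[C@@H]2CC(C)=C[C@H]2C[C@@](C)(O[Si](C)(C)C(C)(C)C)C[C@@H]1O[Si](C)(C)C(C)(C)C | intermediate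
27 | (3aR,4S,5S,7R,8aS)‑2,7‑dimethyl‑4‑(propan‑2‑yl)‑3,3a,4,5,6,7,8,8a‑octahydroazulene‑5,7‑diol | CC(C)[C@H]1[C@@H]2CC(C)=C[C@H]2C[C@@](C)(O)C[C@@H]1O | intermediate
28 | 4‑(acetyloxy)benzoyl chloride | CC(=O)Oc1ccc(cc1)C(Cl)=O | starting material
29 | (3aR,4S,5S,7R,8aS)‑7‑hydroxy‑2,7‑dimethyl‑4‑(propan‑2‑yl)‑3,3a,4,5,6,7,8,8a‑octahydroazulen‑5‑yl 4‑(acetyloxy)benzoate | CC(C)[C@H]1[C@@H]2CC(C)=C[C@H]2C[C@@](C)(O)C[C@@H]1OC(=O)c1ccc(OC(C)=O)cc1 | intermediate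
30 | (1S,2R,3aR,4S,5S,7R,8aS)‑1,2‑epoxy‑7‑hydroxy‑2,7‑dimethyl‑4‑(propan‑2‑yl)decahydroazulen‑5‑yl 4‑(acetyloxy)benzoate | CC(C)[C@H]1[C@@H]2C[C@@]3(C)O[C@H]3[C@H]2C[C@@](C)(O)C[C@@H]1OC(=O)c1ccc(OC(C)=O)cc1 | intermediate
31 | (1S,2R,3aR,4S,5S,7R,8aS)‑1,2‑epoxy‑7‑hydroxy‑2,7‑dimethyl‑4‑(propan‑2‑yl)decahydroazulen‑5‑yl 4‑hydroxybenzoate | CC(C)[C@H]1[C@@H]2C[C@@]3(C)O[C@H]3[C@H]2C[C@@](C)(O)C[C@@H]1OC(=O)c1ccc(O)cc1 | target

**Totals**
Total step count: 22. Longest linear sequence: 21 steps (steps 1–3 and 5–22; step 4 is a one‑step side branch).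

**Three steps most likely to fail, with fallbacks**

Step 13 (ring‑closing metathesis onto a 2‑substituted acrolein next to a branched allylic centre; risk of slow turnover or oligomers). The fallback sets out from 14 and closes the ring by carbonyl condensation instead of metathesis. Ozonolysis of the only alkene of 14 (O3, CH2Cl2–MeOH, −78 °C; PPh3) gives the dialdehyde (2R,3S,5R)‑3,5‑bis(TBSO)‑5‑methyl‑2‑(propan‑2‑yl)octanedial F4. Dibenzylammonium trifluoroacetate in benzene at 50 °C then forms the enamine of the unbranched aldehyde only, which attacks the α‑branched aldehyde intramolecularly and dehydrates to the cycloheptenecarbaldehyde. The route is rejoined at 19, bypassing 15–18.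

Step 15 (anionic oxy‑Cope; risk of poor facial control at C3a or silyl migration under KH). The fallback sets out from 19 and swaps the sigmatropic shift for a copper‑mediated conjugate addition. Pinnick oxidation (NaClO2, NaH2PO4, 2‑methyl‑2‑butene, t‑BuOH–H2O) gives the cycloheptenecarboxylic acid F1, and MeI with K2CO3 in DMF gives its methyl ester F2. Conjugate addition of the allylic copper reagent made from 2‑methylallylmagnesium chloride and CuBr·SMe2 with Me3SiCl (THF, −78 °C), trans to the isopropyl group, followed by NaOMe/MeOH equilibration, gives the all‑trans methallyl ester F3. i‑Bu2AlH in CH2Cl2 at −78 °C reduces F3 to the aldehyde, and the route is rejoined at 24.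

Step 21 (directed epoxidation from a tertiary bishomoallylic hydroxyl; risk of slow delivery or face leakage). The fallback sets out from 26 and builds the epoxide through a halohydrin before deprotection. NBS in aqueous THF places bromine at C1 on the face away from the C8 methylene and water at the tertiary C2 on the opposite face, giving the bromohydrin (1R,2R,3aS,4S,5S,7R,8aS)‑1‑bromo‑5,7‑bis(TBSO)‑2,7‑dimethyl‑4‑(propan‑2‑yl)decahydroazulen‑2‑ol F5. K2CO3 in MeOH closes it with inversion at C1 to the bis‑silyl epoxide F6, which has the same epoxide face as 30. Bu4NF in THF gives the epoxy diol F7, and selective acylation of its secondary hydroxyl with 28 (pyridine, DMAP) rejoins the route at 30.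

**Further compounds**
F1 | step 15 | (3S,4S,6R)‑4,6‑bis(TBSO)‑6‑methyl‑3‑(propan‑2‑yl)cyclohept‑1‑ene‑1‑carboxylic acid | CC(C)[C@H]1C=C(C(O)=O)C[C@@](C)(O[Si](C)(C)C(C)(C)C)C[C@@H]1O[Si](C)(C)C(C)(C)C
F2 | step 15 | methyl (3S,4S,6R)‑4,6‑bis(TBSO)‑6‑methyl‑3‑(propan‑2‑yl)cyclohept‑1‑ene‑1‑carboxylate | CC(C)[C@H]1C=C(C(=O)OC)C[C@@](C)(O[Si](C)(C)C(C)(C)C)C[C@@H]1O[Si](C)(C)C(C)(C)C
F3 | step 15 | methyl (1S,2S,3S,4S,6R)‑4,6‑bis(TBSO)‑6‑methyl‑2‑(2‑methylprop‑2‑en‑1‑yl)‑3‑(propan‑2‑yl)cycloheptane‑1‑carboxylate | CC(C)[C@H]1[C@H](CC(C)=C)[C@@H](C(=O)OC)C[C@@](C)(O[Si](C)(C)C(C)(C)C)C[C@@H]1O[Si](C)(C)C(C)(C)C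
F4 | step 13 | (2R,3S,5R)‑3,5‑bis(TBSO)‑5‑methyl‑2‑(propan‑2‑yl)octanedial | CC(C)[C@@H](C=O)[C@@H](O[Si](C)(C)C(C)(C)C)C[C@](C)(O[Si](C)(C)C(C)(C)C)CCC=O
F5 | step 21 | (1R,2R,3aS,4S,5S,7R,8aS)‑1‑bromo‑5,7‑bis(TBSO)‑2,7‑dimethyl‑4‑(propan‑2‑yl)decahydroazulen‑2‑ol | CC(C)[C@H]1[C@@H]2C[C@@](C)(O)[C@H](Br)[C@H]2C[C@@](C)(O[Si](C)(C)C(C)(C)C)C[C@@H]1O[Si](C)(C)C(C)(C)C
F6 | step 21 | (1S,2R,3aR,4S,5S,7R,8aS)‑5,7‑bis(TBSO)‑1,2‑epoxy‑2,7‑dimethyl‑4‑(propan‑2‑yl)decahydroazulene | CC(C)[C@H]1[C@@H]2C[C@@]3(C)O[C@H]3[C@H]2C[C@@](C)(O[Si](C)(C)C(C)(C)C)C[C@@H]1O[Si](C)(C)C(C)(C)C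
F7 | step 21 | (1S,2R,3aR,4S,5S,7R,8aS)‑1,2‑epoxy‑2,7‑dimethyl‑4‑(propan‑2‑yl)decahydroazulene‑5,7‑diol | CC(C)[C@H]1[C@@H]2C[C@@]3(C)O[C@H]3[C@H]2C[C@@](C)(O)C[C@@H]1O
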